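(The data are calculated on assumed constants, and the scatter is random.)

| flask | Q | X | E | remark | time |
|---|---|---|---|---|---|
| grey | 15 mM | 19.5 mM | 30 mM | run made earlier |  |
| teal | 15 mM | 9.8 mM | 30 mM | run made earlier |  |
| blue | 15 mM | 39 mM | 30 mM | run made earlier |  |
| amber | 22 mM | 19.5 mM | 30 mM | run made earlier |  |
| elm | 15 mM (fed, over 1.0 h) | 19.5 mM | 30.0 mM | all else is in the flask from the start; the feed brings no volume worth counting | 80 min |
| maple | 15 mM | 19.5 mM (in portions, 5, over 1.0 h) | 30.0 mM | first portion at the start, last at 1.0 h | 80 min |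
| larch | 15 mM | 19.5 mM (fed, over 1.0 h) | 30.0 mM | all else is in the flask from the start; the feed brings no volume worth counting | 80 min |
| oak | 15 mM | 19.5 mM | 30.0 mM | everything together at the start | 80 min |
| alder | 15 mM | 19.5 mM (fed, over 6.0 min) | 30.0 mM | all else is in the flask from the start; the feed brings no volume worth counting | 80 min |

| run | time / min | J / % | D / % |
|---|---|---|---|
| grey | 15.0 | 0 | 3.3 |
| grey | 30.0 | 3.2 | 6.5 |
| grey | 50.0 | 4.0 | 6.2 |
| grey | 60.0 | 3.0 | 7.1 |
| grey | 80.0 | 3.6 | 7.1 |
| teal | 6.00 | 0 | 0.6 |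
| teal | 15.0 | 0.3 | 0 |
| teal | 30.0 | 0.9 | 0.1 |
| teal | 50.0 | 1.5 | 0.4 |
| teal | 60.0 | 0.3 | 1.6 |
| blue | 6.00 | 2.9 | 6.9 |
| blue | 15.0 | 1.5 | 13.6 |
| blue | 30.0 | 4.7 | 18.1 |
| blue | 50.0 | 4.6 | 20.3 |
| blue | 60.0 | 4.5 | 19.5 |
| amber | 5.00 | 0.6 | 2.3 |
| amber | 10.0 | 0.9 | 1.7 |
| amber | 20.0 | 2.6 | 1.1 |
| amber | 30.0 | 1.3 | 0.7 |
| amber | 60.0 | 3.4 | 1.9 |

(readings scatter by 1 percentage point)

- the numbers in the tables scatter with a standard deviation of 1 percentage point

* which flask leads in share of J in J plus D ("all alike" within 1.5 percentage points) (elm / maple / larch / oak / alder / all alike)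
* share of J in J plus D at the end, elm
* share of J in J plus D at the end, maple
* share of J in J plus D at the end, larch
* share of J in J plus D at the end, oak
* share of J in J plus D at the end, alder

- From 50.0 min on, grey holds level within the scatter of 1 point. Its J averages 3.53 % and its D 6.80 %, and I book that as its end.
- I keep the books on Q, which I take as the limiting reagent, with X at 1.30 per Q in grey.
- First entry: each Q in J has taken two X, and each Q in D one X more. Each X taken frees one E.
- Second entry: the other 89.7 % of Q in grey is unread. I give it half an X per Q, a value I choose so that grey and blue agree.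
- Grey's books then close at cX 8.65 mM and cE 40.8 mM.
- From 30.0 min on, blue averages J 4.60 % and D 19.3 %. Its books close at cX 23.2 mM and cE 45.8 mM.
- Grey gives 9.08 and blue 8.28 for the exchange quotient W, the reaction quotient cD·cE/(cJ·cX) of J + X to D + E.
- If W holds, the share of J in J plus D is 1/(1 + W·cX/cE). Oak repeats grey, so I commit to 34.2 % for oak, and I expect alder close to it.
- Blue has more X per Q and puts 23.9 % of Q into J and D, against 10.3 % in grey.
- Feeding Q keeps X high per Q, so I expect elm to put more Q into J and D. These take more X per Q than the unread entry, so cX/cE falls and the share rises.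
- From 30.0 min on, amber has less X per Q and reads 3.65 % of Q in J and D, against 10.3 % in grey.
- Larch and maple start X low per Q, so I expect them to put less Q into J and D, with cX/cE higher and the share lower. I put elm first, then oak and alder, then larch and maple.
- The forecast differs: larch leads, with elm 31 %, maple 36 %, larch 37 %, oak 34 % and alder 34 %: “Larch leads narrowly”.
- The flasks give elm 41.6 %, maple 33.5 %, larch 33.8 %, oak 37.3 % and alder 36.9 %, so elm leads.

    Q + G → Z (k = 1.30 M⁻¹ s⁻¹)
    J + X ⇌ E + D (K = 8.30, k = 0.660 M⁻¹ s⁻¹)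
    G + X → E + J (k = 0.0860 M⁻¹ s⁻¹)
    Q + X → E + G (k = 0.0780 M⁻¹ s⁻¹)

- In elm at 80.0 min, cX is 7.24 mM and cE is 42.3 mM, so W gives a share of 39.1 % against 41.6 %. At that time elm uses Q by the step with X 1.3 times as fast as by the step with G. Z, with two Q in each, holds 77.0 % of the Q charged in elm, against 88.0 % in oak. A neighbour of elm with 78 mM of X ends at cX 44.4 mM and cE 63.6 mM, where W gives 13.6 % against the simulated 14.7 %.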